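# Proposed synthesis of CNP0208264.1, the (2S,3R)-trans 3,3''-linked naringenin–apigenin biflavonoid (16), by aryne annulation of a chiral β-hydroxy ester

## Analysis of the target

- The target 16 is a 3,3''-linked biflavonoid. A naringenin-type flavanone (rings A, C and B) is bonded through C3 to C3'' of an apigenin-type flavone, and six phenols are free.
- There are two adjacent stereocentres, C2 (S) and C3 (R), in a trans relationship. The 4-hydroxyphenyl group on C2 and the chromonyl group on C3 are both equatorial, and H2 and H3 are antiperiplanar.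
- C3 lies α to the C4 ketone and is enolisable, and the trans arrangement is the thermodynamic one. C2 is therefore the only centre whose absolute configuration has to be installed.
- C2 is also the weak point. It is a benzylic aryl ether β to the ketone: base can open ring C by a retro-oxa-Michael reaction, and strong Lewis acids can ionise the C2–O1 bond. Either event racemises it.
- The polyphenol is sensitive to oxidation, which argues for a neutral final deprotection.
- The difficulty is to build the crowded C3–C3'' junction and to carry an enantiopure C2 through the closure of ring C without exposing it to equilibrating conditions.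
- The plan rests on ring A. O1 on C8a and the C4 carbonyl on C4a sit on neighbouring carbons, with oxygens at C5 and C7. A 3,5-dioxygenated benzyne gives exactly this pattern when one aryne carbon takes an oxygen nucleophile and the other an acyl group.

## Retrosynthetic reasoning

**16 from 15.** The six phenols are masked as benzyl ethers and the six O–CH2 bonds are cut last. Benzyl is preferred to methyl because aryl methyl ethers need a strong boron Lewis acid at room temperature, under which the C2–O1 bond of a flavanone with an oxygenated 2-aryl group can ionise. Hydrogenolysis is neutral. The forward step must remove six groups without reducing the chromone or cleaving C2–O1.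

**15 from 8 and 13.** The bonds O1–C8a and C4–C4a are cut together. This removes ring A as the aryne 14 (released from 13) and leaves the open-chain hydroxy ester 8, whose carbinol carbon is C2 and whose ester carbon is C4. Cutting here, and not at O1–C2 or C2–C3, means the C2–O bond already exists in 8 and is never broken, so C2 is set in a stable acyclic compound by a well-understood reaction. The forward reaction must attach the hydroxyl oxygen to the aryne carbon remote from the flanking benzyloxy group, and the resulting aryl anion must then acylate itself on the ester.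

**8 from 7.** The C–H bond of the carbinol is cut, which leads back to the aryl ketone 7. The α-carbon of 7 lies between ester, ketone and chromone and racemises by enolisation, so a catalyst-controlled reduction can convert all of 7 into one carbinol configuration. The α-carbon is not critical because it becomes the enolisable C3.

**7 from 6 and 2.** The bond between the α-carbon and the ketone carbon is cut (ester enolate acylation). The acid chloride 2 is the same reagent that supplies the other 4-oxygenated phenyl ring, so one building block serves twice.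

**6 from 5, and 5 from 3 and 4.** The pyranone ring of the flavone is opened at O1''–C2'' to the o-hydroxyaryl 1,3-diketone 5. The acetic ester arm is then cut at the central carbon of the diketone, giving 3 and the bromoester 4. That carbon is the most nucleophilic position of 3, so the future C3'' substituent goes on before the ring is closed and no flavone C–H has to be functionalised.

**3 from 1 and 2.** The diketone is cut between the methylene carbon and the aroyl carbon (Claisen-type acylation of the acetophenone 1).

**13 from 11, 10 and 9.** The o-silylaryl triflate is traced to phenol 9 by the standard sequence: bromination ortho to the hydroxyl (10), O-silylation (11), and bromine–lithium exchange with migration of silicon from oxygen to carbon (12) followed by triflation. The silyl group must end on the carbon between the oxygen-bearing carbons, because this fixes which aryne carbon carries the flanking benzyloxy group.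

## Alternatives that were turned down

**Alternative 1: Stetter closure of ring C.**
- Disconnection: C3–C4. A chiral triazolylidene carbene would turn the aldehyde of the racemic aryl ether A2 into an acyl-anion equivalent, which adds to the tethered alkylidene 1,3-diketone and gives flavanone A1. The open diketone on C3 of A1 is closed to the flavone later, by the same acid that removes the methoxymethyl groups.
- For it: it is catalytic, and carbene-catalysed closure of salicylaldehyde ethers to chroman-4-ones is well documented. On the precedent for ring closure it is stronger than the aryne annulation.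
- Against it: the aldehyde of A2 is electron-rich and flanked by two ortho oxygens, and the acceptor is β-branched. C2 of A2 must racemise through a dienolate faster than the ring closes, and the same dienolate can expel the aryloxide. A2 itself needs a condensation of a hindered unsymmetrical diketone with a labile α-aryloxy aldehyde.
- Comparison: the chosen route offers instead a C2 that is set by a ketone reduction in a stable compound and a flavone that is already in place. The step count is not better for A1.

**Alternative 2: vinyl o-quinone methide closure to a flavene.**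
- Disconnection: O1–C2 of a 2H-chromene. A chiral N-triflyl phosphoramide would ionise the racemic allylic alcohol A4 to a vinyl o-quinone methide ion pair, and the phenol oxygen would close onto C2 to give chromene A3.
- For it: C2 is created catalytically from a racemate in the ring-forming event itself. On this point it is stronger than the chosen route.
- Against it: A3 is at the wrong oxidation level. The C3=C4 bond must be hydrated with oxygen at C4 and then oxidised, on a hindered trisubstituted alkene, and C3 is set only by substrate control. The cation from A4 is stabilised by three methoxy groups and an anisyl group, so it should be long-lived and loosely paired. A 2-aryl-2H-chromene can also racemise by reversible electrocyclic ring opening. The end game needs a six-fold demethylation with BBr3.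
- Comparison: the chosen route gives the C4 ketone directly, C3 by thermodynamics, and a neutral last step.

**Alternative 3: o-quinone methide cycloaddition onto a 3-styrylflavone.**
- Disconnection: O1–C2 and C3–C4 in one [4+2] event. A confined chiral imidodiphosphorimidate acid would turn acetal A7 into a 4-methoxy o-quinone methide, which adds across the styryl double bond of flavone A6 to give flavan A5.
- For it: this is the most convergent plan. Two bonds, ring C and both stereocentres arise in one step from two halves of similar size, and the E geometry of A6 translates into the trans relationship. On convergency it is stronger than the chosen route.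
- Against it: the alkene of A6 is 1,2-disubstituted and carries a very large, electron-poor chromonyl group that the catalyst pocket must accept. A5 has a surplus C4 methoxy stereocentre that must be oxidised to the ketone on a very electron-rich scaffold. The methyl ethers again call for BBr3.
- Comparison: the chosen route offers a stereo-setting step with a predictable model, the correct oxidation state at C4 from the ring closure itself, and a risky step that cannot damage the stereochemistry already set.

Key step: step 9

Remark 1: C2 of 8 becomes the enolisable C3 of 15, so only the carbinol carbon of 8 has to be controlled. 8 is written as the anti isomer, which maps directly onto the trans flavanone; its C2 epimer would converge on 15 by equilibration.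

Remark 2: benzyl ethers are used on all six phenols, and 1, 2, 4 and 9 are taken to be commercially available.

## Route

Step 1
Reactants: 1 1-[2,4-bis(benzyloxy)-6-hydroxyphenyl]ethan-1-one; 2 4-(benzyloxy)benzoyl chloride
Product: 3 1-[2,4-bis(benzyloxy)-6-hydroxyphenyl]-3-[4-(benzyloxy)phenyl]propane-1,3-dione
Conditions: LiN(SiMe3)2 (3.3 equiv), THF, −78 to −10 °C; 2 (1.05 equiv), −78 °C to rt; aq HCl
Reagents that add atoms: none
Why: Excess amide base forms the phenoxide–enolate dianion of 1, whose enolate carbon is acylated by the aroyl chloride (Claisen-type acylation, the one-flask equivalent of a Baker–Venkataraman sequence). The diketonate that forms consumes the third equivalent of base and is not acylated further.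

Step 2
Reactants: 3 1-[2,4-bis(benzyloxy)-6-hydroxyphenyl]-3-[4-(benzyloxy)phenyl]propane-1,3-dione; 4 methyl bromoacetate
Product: 5 methyl 3-[4-(benzyloxy)benzoyl]-4-[2,4-bis(benzyloxy)-6-hydroxyphenyl]-4-oxobutanoate
Conditions: K2CO3 (1.0 equiv), acetone, 0 °C to rt
Reagents that add atoms: none
Why: One equivalent of carbonate deprotonates the more acidic 1,3-diketone in preference to the chelated phenol, and the soft diketonate carbon is alkylated by the activated bromide (C-alkylation of a 1,3-dicarbonyl compound). The new centre is stereolabile and disappears in step 3.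

Step 3
Reactants: 5 methyl 3-[4-(benzyloxy)benzoyl]-4-[2,4-bis(benzyloxy)-6-hydroxyphenyl]-4-oxobutanoate
Product: 6 methyl 2-{5,7-bis(benzyloxy)-2-[4-(benzyloxy)phenyl]-4-oxo-4H-chromen-3-yl}acetate
Conditions: p-TsOH·H2O (10 mol %), toluene, 90 °C
Reagents that add atoms: none
Why: The phenol adds to the aroyl carbonyl and the hemiketal loses water to give the 4-pyranone ring (acid cyclodehydration as used in flavone synthesis). The alkylated carbon becomes C3 of the flavone, and benzyl ethers and the ester tolerate the catalytic acid.

Step 4
Reactants: 6 methyl 2-{5,7-bis(benzyloxy)-2-[4-(benzyloxy)phenyl]-4-oxo-4H-chromen-3-yl}acetate; 2 4-(benzyloxy)benzoyl chloride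
Product: 7 methyl 3-[4-(benzyloxy)phenyl]-2-{5,7-bis(benzyloxy)-2-[4-(benzyloxy)phenyl]-4-oxo-4H-chromen-3-yl}-3-oxopropanoate (racemic, stereolabile)
Conditions: LiN(SiMe3)2 (2.2 equiv), THF, −78 °C; 2 (1.1 equiv), −78 to 0 °C; aq NH4Cl
Reagents that add atoms: none
Why: The lithium ester enolate is C-acylated by the acid chloride (crossed Claisen acylation). The second equivalent of base converts the more acidic β-keto ester into its enolate and so protects it from further acylation.

Step 5
Reactants: 7 methyl 3-[4-(benzyloxy)phenyl]-2-{5,7-bis(benzyloxy)-2-[4-(benzyloxy)phenyl]-4-oxo-4H-chromen-3-yl}-3-oxopropanoate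
Product: 8 methyl (2R,3S)-3-[4-(benzyloxy)phenyl]-2-{5,7-bis(benzyloxy)-2-[4-(benzyloxy)phenyl]-4-oxo-4H-chromen-3-yl}-3-hydroxypropanoate
Conditions: RuCl[(S,S)-TsDPEN](p-cymene) (3 mol %), HCO2H–Et3N (5:2), CH2Cl2, 35 °C
Reagents that add atoms: none
Why: Noyori–Ikariya asymmetric transfer hydrogenation with dynamic kinetic resolution: hydride and proton are delivered to one face of the aryl ketone with its aryl ring under the η6-arene, which for the (S,S) catalyst predicts the 3S carbinol, as with aryl alkyl ketones. The α-carbon racemises by enolisation faster than reduction, so all of 7 is funnelled; the anti isomer is written, and the configuration of this carbon is not critical. The chromone enone is not a substrate for this catalyst.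

Step 6
Reactants: 9 3,5-bis(benzyloxy)phenol
Product: 10 2-bromo-3,5-bis(benzyloxy)phenol
Conditions: NBS (1.0 equiv), CH2Cl2, −78 °C to rt
Reagents that add atoms: N-bromosuccinimide, O=C1CCC(=O)N1Br
Why: Electrophilic aromatic bromination of a phloroglucinol-type ring. The position ortho to the free hydroxyl is statistically and sterically favoured over the carbon between the two benzyloxy groups, and one equivalent at low temperature limits dibromination.

Step 7
Reactants: 10 2-bromo-3,5-bis(benzyloxy)phenol
Product: 11 [2-bromo-3,5-bis(benzyloxy)phenoxy]trimethylsilane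
Conditions: HN(SiMe3)2, THF, 65 °C; concentrate
Reagents that add atoms: hexamethyldisilazane, C[Si](C)(C)N[Si](C)(C)C
Why: O-Silylation of the phenol with the disilazane. Ammonia is the only by-product, so the crude silyl ether can be used after evaporation.

Step 8
Reactants: 11 [2-bromo-3,5-bis(benzyloxy)phenoxy]trimethylsilane
Product: 13 3,5-bis(benzyloxy)-2-(trimethylsilyl)phenyl trifluoromethanesulfonate, via lithium silylphenoxide 12 (not isolated)
Conditions: n-BuLi, THF, −100 °C; then Tf2O, −100 to −78 °C
Reagents that add atoms: trifluoromethanesulfonic anhydride, O=S(=O)(OS(=O)(=O)C(F)(F)F)C(F)(F)F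
Why: Bromine–lithium exchange gives an aryllithium that takes the silyl group from the neighbouring oxygen (retro-Brook 1,3-shift), and the phenoxide is then triflated. This is the standard route to o-silylaryl triflates.

Step 9
Reactants: 8 methyl (2R,3S)-3-[4-(benzyloxy)phenyl]-2-{5,7-bis(benzyloxy)-2-[4-(benzyloxy)phenyl]-4-oxo-4H-chromen-3-yl}-3-hydroxypropanoate; 13 3,5-bis(benzyloxy)-2-(trimethylsilyl)phenyl trifluoromethanesulfonate
Product: 15 (2S,3R)-5,7-bis(benzyloxy)-2-[4-(benzyloxy)phenyl]-3-{5,7-bis(benzyloxy)-2-[4-(benzyloxy)phenyl]-4-oxo-4H-chromen-3-yl}chroman-4-one, via 3,5-bis(benzyloxy)benzyne 14 (not isolated)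
Conditions: 13 (2.0 equiv), CsF (5 equiv), THF, 65 °C
Reagents that add atoms: none
Why: Proposed new method: fluoride attacks the silicon of 13 and expels triflate to give aryne 14; the hydroxyl of 8, hydrogen-bonded to fluoride and acting as a caesium alkoxide equivalent, adds through oxygen to the aryne carbon remote from the flanking benzyloxy group (O1–C8a), and the aryl anion so formed, placed between two oxygen-bearing carbons, attacks the ester carbonyl and expels methoxide (C4–C4a). The closest known reactions are the fluoride-promoted annulations of arynes with methyl salicylates and anthranilates, where O- or N-arylation is followed by the same acyl capture to give xanthones and acridones, and the insertion of arynes into unsaturated carboxylic acids that leads to chroman-4-ones; an aliphatic secondary hydroxyl on a flexible tether has not been used in this way. Ring C closes in the 6-exo-trig mode. No stereocentre is created: the C2–O bond of the carbinol is never broken, so its configuration is retained, and C3, now α to the ketone, is under thermodynamic control and rests trans with both substituents equatorial. The step needs regioselective addition, which the inductive polarisation and distortion of the aryne by the neighbouring benzyloxy group should secure. It also needs acyl capture to outrun protonation, which the six-membered transition state, the lack of acidic hydrogen in THF and the weakness of fluoride as a base (the ester α-hydrogen stays in place) are meant to secure. The excess of 13 takes up the released methoxide by attack at silicon, which spares the base-sensitive C2–O1 bond of 15.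

Step 10
Reactants: 15 (2S,3R)-5,7-bis(benzyloxy)-2-[4-(benzyloxy)phenyl]-3-{5,7-bis(benzyloxy)-2-[4-(benzyloxy)phenyl]-4-oxo-4H-chromen-3-yl}chroman-4-one
Product: 16 (2S,3R)-5,7-dihydroxy-3-[5,7-dihydroxy-2-(4-hydroxyphenyl)-4-oxo-4H-chromen-3-yl]-2-(4-hydroxyphenyl)chroman-4-one
Conditions: H2 (1 atm), Pd(OH)2/C, EtOAc–MeOH, rt
Reagents that add atoms: none
Why: Catalytic hydrogenolysis cleaves the six aryl benzyl ethers under neutral conditions, so neither C2 nor C3 is exposed to acid or base. The tetrasubstituted chromone double bond and the hydrogen-bonded aryl ketones should not be reduced at atmospheric pressure, and the reaction is stopped at full conversion to spare the C2–O1 bond.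

## Compound list

1 | 1-[2,4-bis(benzyloxy)-6-hydroxyphenyl]ethan-1-one | CC(=O)c1c(O)cc(OCc2ccccc2)cc1OCc1ccccc1 | starting material
2 | 4-(benzyloxy)benzoyl chloride | O=C(Cl)c1ccc(OCc2ccccc2)cc1 | starting material
3 | 1-[2,4-bis(benzyloxy)-6-hydroxyphenyl]-3-[4-(benzyloxy)phenyl]propane-1,3-dione | O=C(CC(=O)c1ccc(OCc2ccccc2)cc1)c1c(O)cc(OCc2ccccc2)cc1OCc1ccccc1 | intermediate
4 | methyl bromoacetate | COC(=O)CBr | starting material
5 | methyl 3-[4-(benzyloxy)benzoyl]-4-[2,4-bis(benzyloxy)-6-hydroxyphenyl]-4-oxobutanoate | COC(=O)CC(C(=O)c1ccc(OCc2ccccc2)cc1)C(=O)c1c(O)cc(OCc2ccccc2)cc1OCc1ccccc1 | intermediate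
6 | methyl 2-{5,7-bis(benzyloxy)-2-[4-(benzyloxy)phenyl]-4-oxo-4H-chromen-3-yl}acetate | COC(=O)Cc1c(-c2ccc(OCc3ccccc3)cc2)oc2cc(OCc3ccccc3)cc(OCc3ccccc3)c2c1=O | intermediate
7 | methyl 3-[4-(benzyloxy)phenyl]-2-{5,7-bis(benzyloxy)-2-[4-(benzyloxy)phenyl]-4-oxo-4H-chromen-3-yl}-3-oxopropanoate (racemic, stereolabile) | COC(=O)C(C(=O)c1ccc(OCc2ccccc2)cc1)c1c(-c2ccc(OCc3ccccc3)cc2)oc2cc(OCc3ccccc3)cc(OCc3ccccc3)c2c1=O | intermediate
8 | methyl (2R,3S)-3-[4-(benzyloxy)phenyl]-2-{5,7-bis(benzyloxy)-2-[4-(benzyloxy)phenyl]-4-oxo-4H-chromen-3-yl}-3-hydroxypropanoate | O[C@H](c1ccc(OCc2ccccc2)cc1)[C@H](C(=O)OC)c1c(-c2ccc(OCc3ccccc3)cc2)oc2cc(OCc3ccccc3)cc(OCc3ccccc3)c2c1=O | intermediate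
9 | 3,5-bis(benzyloxy)phenol | Oc1cc(OCc2ccccc2)cc(OCc2ccccc2)c1 | starting material
10 | 2-bromo-3,5-bis(benzyloxy)phenol | Oc1cc(OCc2ccccc2)cc(OCc2ccccc2)c1Br | intermediate
11 | [2-bromo-3,5-bis(benzyloxy)phenoxy]trimethylsilane | C[Si](C)(C)Oc1cc(OCc2ccccc2)cc(OCc2ccccc2)c1Br | intermediate
12 | lithium 3,5-bis(benzyloxy)-2-(trimethylsilyl)phenoxide (not isolated) | [Li+].[O-]c1cc(OCc2ccccc2)cc(OCc2ccccc2)c1[Si](C)(C)C | intermediate
13 | 3,5-bis(benzyloxy)-2-(trimethylsilyl)phenyl trifluoromethanesulfonate | C[Si](C)(C)c1c(OCc2ccccc2)cc(OCc2ccccc2)cc1OS(=O)(=O)C(F)(F)F | intermediate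
14 | 3,5-bis(benzyloxy)benzyne (not isolated) | C1#CC(OCc2ccccc2)=CC(OCc2ccccc2)=C1 | intermediate
15 | (2S,3R)-5,7-bis(benzyloxy)-2-[4-(benzyloxy)phenyl]-3-{5,7-bis(benzyloxy)-2-[4-(benzyloxy)phenyl]-4-oxo-4H-chromen-3-yl}chroman-4-one | O=C1c2c(OCc3ccccc3)cc(OCc3ccccc3)cc2O[C@H](c2ccc(OCc3ccccc3)cc2)[C@H]1c1c(-c2ccc(OCc3ccccc3)cc2)oc2cc(OCc3ccccc3)cc(OCc3ccccc3)c2c1=O | intermediate
16 | (2S,3R)-5,7-dihydroxy-3-[5,7-dihydroxy-2-(4-hydroxyphenyl)-4-oxo-4H-chromen-3-yl]-2-(4-hydroxyphenyl)chroman-4-one | O=C1c2c(O)cc(O)cc2O[C@H](c2ccc(O)cc2)[C@H]1c1c(-c2ccc(O)cc2)oc2cc(O)cc(O)c2c1=O | target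

## Step count and least certain steps

Total step count: 10. Longest linear sequence: 7 steps (steps 1, 2, 3, 4, 5, 9 and 10, from 1 to 16). The aryne precursor 13 is made in a 3-step side branch (steps 6 to 8).

**Step 9 (key step, proposed new method).**
- Most likely failure: protonation of the aryl anion before it reaches the ester. The hydroxyl proton is handed to fluoride and stays nearby as hydrogen fluoride or bifluoride.
- A second path is an intramolecular proton shift from the acidic C–H next to the ester, followed by β-elimination of the new aryloxide.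
- Further risks are retro-aldol cleavage or dehydration of 8 under the basic fluoride at 65 °C, and ring opening of the product by stray methoxide (retro-oxa-Michael), which would erode C2.
- Fallback, by known chemistry, from 8 back to 15: 8 is dehydrated (MsCl, Et3N, then DBU) to methyl (E)-3-[4-(benzyloxy)phenyl]-2-(chromon-3-yl)prop-2-enoate F1 and saponified (LiOH) to the acrylic acid F2. With 13 and CsF in THF at elevated temperature, F2 undergoes the known insertion of the aryne into the carboxylic acid: the 2'-hydroxychalcone F3 (not isolated) closes by intramolecular oxa-Michael addition to the racemic trans flavanone F4. F4 is resolved by preparative chromatography on a chiral stationary phase to give 15.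
- This fallback gives up the carbinol stereocentre and forms O1–C2 last, under thermodynamic control.

**Step 5.**
- Most likely failure: incomplete reduction, because the ketone is electron-rich and sits next to a fully substituted α-carbon; or weakened face selection, because the bulky chromonyl group competes with the catalyst for control.
- Fallback, from 6 back to 15: 6 is saponified to the acetic acid F5, which is coupled through its mixed pivalic anhydride with lithiated (S)-4-benzyloxazolidin-2-one to the imide F6. An Evans aldol reaction (Bu2BOTf, i-Pr2NEt, 4-(benzyloxy)benzaldehyde, −78 to 0 °C) gives the syn adduct F7 with the required 3S carbinol. Transesterification with MeMgBr in MeOH gives the methyl ester F8, the C2 epimer of 8. F8 enters step 9, and the cis flavanone F9 (not isolated) epimerises at C3 to 15.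

**Step 2.**
- Most likely failure: alkylation at the phenol oxygen or a second alkylation, since phenoxide and diketonate are both present to some extent.
- Fallback, from 3 back to 6: 3 is cyclodehydrated (p-TsOH, toluene) to the flavone F10. Lithiation at C3 with LiN(i-Pr)2 at −78 °C and an iodine quench give the 3-iodoflavone F11. A Negishi-type coupling with the Reformatsky reagent F12 (from 4 and zinc), with Pd2(dba)3 and P(t-Bu)3, gives 6.

**Step 4.**
- Most likely failure: acylation at the enolate oxygen, or a second acylation of the product enolate, on a hindered substrate.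
- Fallback, from 6 back to 7: aldol addition of the lithium enolate of 6 to 4-(benzyloxy)benzaldehyde gives the hydroxy ester F13 as a mixture of stereoisomers, which is oxidised with Dess–Martin periodinane to 7.

**Step 10.**
- Most likely failure: reductive cleavage of the benzylic C2–O1 bond on prolonged hydrogenation, or incomplete removal of the six groups.
- Fallback, from 15 back to 16: Lewis-acid debenzylation with BCl3 in the presence of pentamethylbenzene as cation scavenger in CH2Cl2 at −78 °C. It makes no new compound (F0).

## Further compounds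

F1 | step 9 | methyl (E)-3-[4-(benzyloxy)phenyl]-2-{5,7-bis(benzyloxy)-2-[4-(benzyloxy)phenyl]-4-oxo-4H-chromen-3-yl}prop-2-enoate | COC(=O)/C(=C/c1ccc(OCc2ccccc2)cc1)c1c(-c2ccc(OCc3ccccc3)cc2)oc2cc(OCc3ccccc3)cc(OCc3ccccc3)c2c1=O
F2 | step 9 | (E)-3-[4-(benzyloxy)phenyl]-2-{5,7-bis(benzyloxy)-2-[4-(benzyloxy)phenyl]-4-oxo-4H-chromen-3-yl}prop-2-enoic acid | OC(=O)/C(=C/c1ccc(OCc2ccccc2)cc1)c1c(-c2ccc(OCc3ccccc3)cc2)oc2cc(OCc3ccccc3)cc(OCc3ccccc3)c2c1=O
F3 | step 9 | 1-[2,4-bis(benzyloxy)-6-hydroxyphenyl]-3-[4-(benzyloxy)phenyl]-2-{5,7-bis(benzyloxy)-2-[4-(benzyloxy)phenyl]-4-oxo-4H-chromen-3-yl}prop-2-en-1-one (not isolated) | O=C(C(=Cc1ccc(OCc2ccccc2)cc1)c1c(-c2ccc(OCc3ccccc3)cc2)oc2cc(OCc3ccccc3)cc(OCc3ccccc3)c2c1=O)c1c(O)cc(OCc2ccccc2)cc1OCc1ccccc1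
F4 | step 9 | racemic 2,3-trans form of 15 | O=C1c2c(OCc3ccccc3)cc(OCc3ccccc3)cc2OC(c2ccc(OCc3ccccc3)cc2)C1c1c(-c2ccc(OCc3ccccc3)cc2)oc2cc(OCc3ccccc3)cc(OCc3ccccc3)c2c1=O
F5 | step 5 | 2-{5,7-bis(benzyloxy)-2-[4-(benzyloxy)phenyl]-4-oxo-4H-chromen-3-yl}acetic acid | OC(=O)Cc1c(-c2ccc(OCc3ccccc3)cc2)oc2cc(OCc3ccccc3)cc(OCc3ccccc3)c2c1=O
F6 | step 5 | (S)-4-benzyl-3-(2-{5,7-bis(benzyloxy)-2-[4-(benzyloxy)phenyl]-4-oxo-4H-chromen-3-yl}acetyl)oxazolidin-2-one | O=C1OC[C@H](Cc2ccccc2)N1C(=O)Cc1c(-c2ccc(OCc3ccccc3)cc2)oc2cc(OCc3ccccc3)cc(OCc3ccccc3)c2c1=O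
F7 | step 5 | (S)-4-benzyl-3-[(2S,3S)-3-[4-(benzyloxy)phenyl]-2-{5,7-bis(benzyloxy)-2-[4-(benzyloxy)phenyl]-4-oxo-4H-chromen-3-yl}-3-hydroxypropanoyl]oxazolidin-2-one | O[C@H](c1ccc(OCc2ccccc2)cc1)[C@@H](C(=O)N1C(=O)OC[C@@H]1Cc1ccccc1)c1c(-c2ccc(OCc3ccccc3)cc2)oc2cc(OCc3ccccc3)cc(OCc3ccccc3)c2c1=O
F8 | step 5 | methyl (2S,3S)-3-[4-(benzyloxy)phenyl]-2-{5,7-bis(benzyloxy)-2-[4-(benzyloxy)phenyl]-4-oxo-4H-chromen-3-yl}-3-hydroxypropanoate (C2 epimer of 8) | O[C@H](c1ccc(OCc2ccccc2)cc1)[C@@H](C(=O)OC)c1c(-c2ccc(OCc3ccccc3)cc2)oc2cc(OCc3ccccc3)cc(OCc3ccccc3)c2c1=O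
F9 | step 5 | (2S,3S)-5,7-bis(benzyloxy)-2-[4-(benzyloxy)phenyl]-3-{5,7-bis(benzyloxy)-2-[4-(benzyloxy)phenyl]-4-oxo-4H-chromen-3-yl}chroman-4-one (2,3-cis, C3 epimer of 15, not isolated) | O=C1c2c(OCc3ccccc3)cc(OCc3ccccc3)cc2O[C@H](c2ccc(OCc3ccccc3)cc2)[C@@H]1c1c(-c2ccc(OCc3ccccc3)cc2)oc2cc(OCc3ccccc3)cc(OCc3ccccc3)c2c1=O
F10 | step 2 | 5,7-bis(benzyloxy)-2-[4-(benzyloxy)phenyl]-4H-chromen-4-one | O=c1cc(-c2ccc(OCc3ccccc3)cc2)oc2cc(OCc3ccccc3)cc(OCc3ccccc3)c12
F11 | step 2 | 5,7-bis(benzyloxy)-2-[4-(benzyloxy)phenyl]-3-iodo-4H-chromen-4-one | O=c1c(I)c(-c2ccc(OCc3ccccc3)cc2)oc2cc(OCc3ccccc3)cc(OCc3ccccc3)c12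
F12 | step 2 | bromo(2-methoxy-2-oxoethyl)zinc | COC(=O)C[Zn]Br
F13 | step 4 | methyl 3-[4-(benzyloxy)phenyl]-2-{5,7-bis(benzyloxy)-2-[4-(benzyloxy)phenyl]-4-oxo-4H-chromen-3-yl}-3-hydroxypropanoate (mixture of stereoisomers) | OC(c1ccc(OCc2ccccc2)cc1)C(C(=O)OC)c1c(-c2ccc(OCc3ccccc3)cc2)oc2cc(OCc3ccccc3)cc(OCc3ccccc3)c2c1=O
F0 | step 10 | none | none
A1 | alternative 1 | 2,3-trans (2S,3R) flavanone carrying an open 1,3-diketone at C3, heptakis(methoxymethyl) ether | O=C1c2c(OCOC)cc(OCOC)cc2O[C@H](c2ccc(OCOC)cc2)[C@H]1C(C(=O)c1ccc(OCOC)cc1)C(=O)c1c(OCOC)cc(OCOC)cc1OCOC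
A2 | alternative 1 | racemic 2-formyl-3,5-bis(methoxymethoxy)phenyl ether of the γ-hydroxy alkylidene 1,3-diketone | O=Cc1c(OCOC)cc(OCOC)cc1OC(c1ccc(OCOC)cc1)C=C(C(=O)c1ccc(OCOC)cc1)C(=O)c1c(OCOC)cc(OCOC)cc1OCOC
A3 | alternative 2 | (2R)-3-[5,7-dimethoxy-2-(4-methoxyphenyl)-4-oxo-4H-chromen-3-yl]-5,7-dimethoxy-2-(4-methoxyphenyl)-2H-chromene (C2 arranged in space as in the target) | C1=C(c2c(-c3ccc(OC)cc3)oc3cc(OC)cc(OC)c3c2=O)[C@@H](c2ccc(OC)cc2)Oc2cc(OC)cc(OC)c12
A4 | alternative 2 | racemic 2-{1-hydroxy-2-[5,7-dimethoxy-2-(4-methoxyphenyl)-4-oxo-4H-chromen-3-yl]-3-(4-methoxyphenyl)prop-2-en-1-yl}-3,5-dimethoxyphenol | OC(c1c(O)cc(OC)cc1OC)C(=Cc1ccc(OC)cc1)c1c(-c2ccc(OC)cc2)oc2cc(OC)cc(OC)c2c1=O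
A5 | alternative 3 | 2,3-trans-4,5,7-trimethoxy-2-(4-methoxyphenyl)flavan carrying the trimethoxyflavon-3-yl group at C3 (C2 and C3 as in the target, 4-methoxy cis to the C2 aryl group) | CO[C@@H]1c2c(OC)cc(OC)cc2O[C@H](c2ccc(OC)cc2)[C@H]1c1c(-c2ccc(OC)cc2)oc2cc(OC)cc(OC)c2c1=O
A6 | alternative 3 | (E)-5,7-dimethoxy-2-(4-methoxyphenyl)-3-(4-methoxystyryl)-4H-chromen-4-one | COc1ccc(/C=C/c2c(-c3ccc(OC)cc3)oc3cc(OC)cc(OC)c3c2=O)cc1
A7 | alternative 3 | 2-(dimethoxymethyl)-3,5-dimethoxyphenol | COC(OC)c1c(O)cc(OC)cc1OC
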